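## Structural features

Hansfordiol C (12) is a 5-alkylresorcinol: one benzene ring with hydroxyls on C1 and C3 and an unbranched seventeen-carbon chain on C5, and no other ring. With the chain numbered from the benzylic carbon C1' to the methyl C17', its only functional group is the secondary hydroxyl at C15'. C15' is also the only stereocentre, and it is S (O > C14' > C16' > H). It has no stereochemical neighbour: fourteen methylenes separate it from the ring, and its two flanks, the C14' methylene and the C16'–C17' ethyl group, are saturated chains that differ only in length. The fragile parts are the electron-rich resorcinol, best kept masked through the organometallic steps, and the secondary carbinol, which is open to substitution or elimination under strong Lewis or Brønsted acids and so narrows the choice of phenol protecting group. The skeleton is trivial. The real difficulty is enantioface discrimination at C15' between ethyl and a long n-alkyl group, and joining that isolated stereocentre to the arene in few steps. The key step uses the fact that C13'–C14' can be held as a triple bond, so that the C15' carbonyl sits between a rod-like sp-hybridized arm and an sp3 ethyl group. Because C1'–C12' are plain methylenes, the same triple bond can then be walked to C1'–C2', where it becomes the handle for bonding to ring carbon C5.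

## Logic of the disconnections

12 ⇒ 10. No skeletal bond is cut. The two phenolic O–H bonds are traced back to O–CH2Ph bonds and the C1'–C2' single bond to a triple bond, because one hydrogenation undoes both changes. Methyl ethers are avoided on purpose: thiolate cleavage of a resorcinol dimethyl ether tends to halt at the monomethyl ether once the first phenoxide has formed, and the boron or hydrogen halides that force the second cleavage endanger the C15' carbinol. The gain is a one-step end-game, and the aryl alkyne in 10 points straight at a C(sp)–C(sp2) coupling. The forward step must saturate C1'≡C2' (through 11) and cleave both benzylic C–O bonds while the C15'–O bond, which is neither benzylic nor allylic, and the aromatic ring stay intact.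

10 ⇒ 8 + 9. The C1'–C5 bond between alkyne and ring is cut. It is the only bond joining chain and ring, and cutting it separates a purchasable arene (9) from a chain (8) that carries all the stereochemical content. The gain is full convergence with no protecting group on the carbinol. The forward coupling must tolerate the free C15' hydroxyl, activate an aryl bromide at low temperature, and outrun oxidative dimerization of 8.

8 ⇒ 6. No bond is cut; the triple bond is moved on paper from C1'≡C2' back to C13'≡C14', next to the carbinol. Only there does the unsaturation help to create the stereocentre: in 8 the hydroxyl lies between two saturated chains, in 6 between an alkynyl and an ethyl group. The gain is that remote functionalization of a C17 chain is no longer needed, since 6 has a plain dodecyl tail. The forward step must drive the triple bond through twelve positions against thermodynamics, end only at the terminus (as the dianion 7), and leave the C15'–H bond untouched.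

6 ⇒ 5. The C15'–H bond is cut, which removes the only stereocentre and leaves an achiral ynone. The forward step must deliver hydrogen to one face of the carbonyl, must not reduce the triple bond, and must run without free base, because 5 is a Michael acceptor with acidic propargylic hydrogens at C12'.

5 ⇒ 1 + 2. The C14'–C15' bond between alkyne and carbonyl is cut into an acetylide donor and an acyl acceptor, both catalogue compounds. The forward addition must stop at the ketone oxidation level, which the chelated adduct 4 formed from 3 ensures, and the quench must keep the released amine from adding to 5.

## Other disconnections considered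

Alternative 1: The cut runs through the aromatic ring. Bonds C1–C2, C3–C4 and C1–C6 of the resorcinol are disconnected, leaving the cyclobutenone A1, which already carries the whole C1'–C17' chain with a silyl-protected C15' hydroxyl, and the ynol ether A2. Forward, heating the two would start a pericyclic cascade: four-electron ring opening of A1, [2+2] cycloaddition of A2, a second ring opening, six-electron electrocyclization and tautomerization, ending in the phenol A3.
- In its favour: the 1,3,5 pattern is fixed by the mechanism, no transition metal or aryl halide is needed, and the neutral thermal conditions do not threaten the silyl ether. On metal-free operation and regiochemical certainty it is the equal of, or better than, the chosen plan.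
- Against it here: the ring of 12 is symmetric and can be bought as 9, so building it spends steps on a solved problem. A1 must be assembled from a terminal alkyne two carbons longer than 8, so the stereocentre still has to be made beforehand by another asymmetric step. A3 then needs an aryl ethyl ether cleavage, the kind of dealkylation the carbinol tolerates badly, plus desilylation.
- Comparison: the cascade is the more intricate mechanism, stereochemical safety is equal (C15' is a spectator in both), and step economy clearly favours the chosen plan (five steps against roughly ten).

Alternative 2: The cut removes two bonds around the stereocentre, C15'–C16' and C13'–C14', giving three pieces: A4, A5 and the (E)-alkenyl bromide A7. Forward, A4 adds to the boron of A5 to give the ate complex A6. A chiral palladium–ferrocenyl bisphosphine catalyst inserts into the C–Br bond of A7, binds the vinyl group of A6, and induces a 1,2-shift of ethyl from boron to carbon as the alkenyl group is delivered to the vinyl terminus, giving the secondary boronic ester A8.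
- In its favour: two skeletal bonds and the stereocentre are made in one catalytic event, so on bond construction per step it is better than the chosen key step, which forms no skeletal bond. Stereocontrol comes from the ligand and needs no contrast between the flanks, which makes it equal in principle. No strongly basic isomerization is involved.
- Against it here: A7 holds C1'–C13' and the arene and needs its own multistep synthesis with E control. A4 is pyrophoric, and a bromide electrophile needs a halide scavenger. Three steps follow A8: stereoretentive C–B oxidation, alkene hydrogenation and unmasking of the phenols, where the methyl ether problem returns.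
- Comparison: alternative 2 is mechanistically more ambitious and more convergent in its key step. The chosen plan is shorter (five steps against about nine), uses cheaper inputs, and relies on a reduction with a broad record on this substrate class.

Alternative 3: The cut is the C12'–C13' bond in the middle of the saturated chain, between the carboxylic acids A9 and A10. Forward, anodic co-oxidation of the two carboxylates on platinum in methanol would expel two molecules of CO2 and couple the two primary radicals to A11, the fully protected target.
- In its favour: the bond forms between two unfunctionalized sp3 carbons far from any sensitive group, and no metal reagent or strong base is used. The stereocentre arrives finished and sees neither base nor metal afterwards, so on stereochemical safety it is the equal of the chosen plan and on reagent hazard arguably the better.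
- Against it here: a mixed Kolbe coupling is statistical, so the cross product competes with both homodimers and one acid must be used in excess. The arene has to be deactivated as its bis-pivalate to survive the anode. A9 needs its own asymmetric step, so the stereochemical problem is moved and not solved; A10 needs its own chain synthesis; and two deprotections follow.
- Comparison: the central cut is the most convergent on paper, but selectivity in the key step and step economy (about ten steps in all) favour the chosen plan.

Key step: step 2

Assumption: 9 is bought as such; the descriptor S at C15' applies to 6, 7, 8, 10, 11 and 12 alike, because in each the C14' branch outranks ethyl.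

## Route

Step 1
Reactants: 1 tetradec-1-yne; 2 N-methoxy-N-methylpropanamide
Product: 5 heptadec-4-yn-3-one, via lithium tetradec-1-ynide 3 (not isolated), via chelated lithium hemiaminal alkoxide 4 (not isolated)
Conditions: n-BuLi, THF, −78 °C; 2, −78 → 0 °C; inverse quench into cold 1 M HCl
Reagents that add atoms: none
Why: Weinreb ketone synthesis: acetylide 3 adds once to 2 and the five-membered N-methoxy chelate 4 holds the tetrahedral stage until the acidic quench, so no tertiary alcohol can form. Quenching into cold acid protonates the released N,O-dimethylhydroxylamine before it can add to the ynone in conjugate fashion.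

Step 2
Reactants: 5 heptadec-4-yn-3-one
Product: 6 (S)-heptadec-4-yn-3-ol
Conditions: Ru[(S,S)-TsNCH(Ph)CH(Ph)NH](p-cymene) (1 mol%, preformed, base-free), i-PrOH, 25 °C, Ar
Reagents that add atoms: none
Why: Noyori-type asymmetric transfer hydrogenation of an α,β-acetylenic ketone. The 16-electron amido complex takes H2 from 2-propanol to become the 18-electron hydride RuH[(S,S)-TsNCH(Ph)CH(Ph)NH2](p-cymene) of divalent ruthenium, which hands the hydride on ruthenium and the proton on nitrogen to the C15' carbonyl in one six-membered outer-sphere transition state, the ketone never binding to the metal. No ring is closed and no skeletal bond is formed; the one new stereocentre, C15', is set by the catalyst alone, since 5 has no other stereo-element. In the chiral pocket the linear alkynyl arm takes the place next to the η6-arene that an aryl group occupies in aryl ketones and the sp3 ethyl group points away, so with the (S,S) ligand hydride should reach the face that gives the S carbinol, the same sense as for other ynones. Chemoselectivity for C=O over C≡C follows from the polar hydride/proton transfer, for which a non-polar triple bond is no acceptor. The preformed amido complex replaces the chloride precatalyst because the chloride needs added base to enter the cycle, and free alkoxide would attack 5 by conjugate addition and propargyl–allenyl isomerization. Because an ynone is a much stronger hydride acceptor than acetone, the equilibrium lies on the side of 6 and back-oxidation, the usual cause of ee erosion in 2-propanol, should be negligible.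

Step 3
Reactants: 6 (S)-heptadec-4-yn-3-ol
Product: 8 (S)-heptadec-16-yn-3-ol, via dipotassium alkoxide acetylide 7 (not isolated)
Conditions: Li, H2N(CH2)3NH2, 70 °C; KOt-Bu, 20 °C; then 6, 20 °C; ice/H2O
Reagents that add atoms: none
Why: Alkyne zipper isomerization: the potassium 3-aminopropylamide made in the flask (without KH) relays the triple bond by propargyl/allenyl proton shifts until it is trapped irreversibly as the terminal acetylide in 7. The C15' alkoxide forms first, blocks migration towards C16' and makes the C15'–H bond too weakly acidic to be removed, so the configuration should survive, as is known for optically active alkynols.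

Step 4
Reactants: 8 (S)-heptadec-16-yn-3-ol; 9 1,3-bis(benzyloxy)-5-bromobenzene
Product: 10 (S)-17-[3,5-bis(benzyloxy)phenyl]heptadec-16-yn-3-ol
Conditions: Pd(PhCN)2Cl2 (3 mol%), [HP(t-Bu)3]BF4 (6 mol%), CuI (2 mol%), i-Pr2NH, dioxane, 25 °C, degassed
Reagents that add atoms: none
Why: Sonogashira coupling: zerovalent palladium carrying the bulky, electron-rich P(t-Bu)3 inserts into the C–Br bond of 9 at room temperature, the copper acetylide of 8 transmetalates, and reductive elimination forms the C1'–C5 bond. The free secondary hydroxyl and the benzyl ethers are inert, and C15' is not involved.

Step 5
Reactants: 10 (S)-17-[3,5-bis(benzyloxy)phenyl]heptadec-16-yn-3-ol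
Product: 12 Hansfordiol C [(S)-5-(15-hydroxyheptadecyl)benzene-1,3-diol], via saturated bis(benzyl) ether 11 (not isolated)
Conditions: H2 (3 atm), Pd/C (10% Pd), EtOAc/MeOH, 25 °C
Reagents that add atoms: none
Why: Heterogeneous hydrogenation saturates C1'≡C2' and the same catalyst then hydrogenolyses both aryl benzyl ethers, releasing toluene. The C15'–O bond is neither benzylic nor allylic and the resorcinol ring is not reduced over palladium at room temperature, so the stereocentre and the arene are untouched.

## Compound list

1 | tetradec-1-yne | C#CCCCCCCCCCCCC | starting material
2 | N-methoxy-N-methylpropanamide | CCC(=O)N(C)OC | starting material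
3 | lithium tetradec-1-ynide | [Li]C#CCCCCCCCCCCCC | intermediate (not isolated)
4 | lithium 3-[methoxy(methyl)amino]heptadec-4-yn-3-olate (chelated tetrahedral adduct, racemic) | CCC(O[Li])(N(C)OC)C#CCCCCCCCCCCCC | intermediate (not isolated)
5 | heptadec-4-yn-3-one | CCC(=O)C#CCCCCCCCCCCCC | intermediate
6 | (S)-heptadec-4-yn-3-ol | CC[C@H](O)C#CCCCCCCCCCCCC | intermediate
7 | dipotassium salt of (S)-heptadec-16-yn-3-ol (C15' alkoxide, terminal acetylide) | CC[C@H]([O-])CCCCCCCCCCCCC#[C-].[K+].[K+] | intermediate (not isolated)
8 | (S)-heptadec-16-yn-3-ol | CC[C@H](O)CCCCCCCCCCCCC#C | intermediate
9 | 1,3-bis(benzyloxy)-5-bromobenzene | Brc1cc(OCc2ccccc2)cc(OCc2ccccc2)c1 | starting material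
10 | (S)-17-[3,5-bis(benzyloxy)phenyl]heptadec-16-yn-3-ol | CC[C@H](O)CCCCCCCCCCCCC#Cc1cc(OCc2ccccc2)cc(OCc2ccccc2)c1 | intermediate
11 | (S)-17-[3,5-bis(benzyloxy)phenyl]heptadecan-3-ol | CC[C@H](O)CCCCCCCCCCCCCCc1cc(OCc2ccccc2)cc(OCc2ccccc2)c1 | intermediate (not isolated)
12 | Hansfordiol C, (S)-5-(15-hydroxyheptadecyl)benzene-1,3-diol | CC[C@H](O)CCCCCCCCCCCCCCc1cc(O)cc(O)c1 | target

## Step count and risk

Total: 5 steps. Longest linear sequence: 5 steps (1 → 5 → 6 → 8 → 10 → 12); 2 and 9 enter as purchased partners.

**Step 2 (key step).** The most likely failure is eroded enantioface discrimination, because ethyl is closer in shape to the alkynyl arm than methyl is. The catalyst may also stall if acid traces from step 1 protonate the amido complex. The sense of induction rests on analogy and would be checked on the first batch by a chiral-ester analysis; if it were reversed, the (R,R) complex would be used. Fallback, from 5 back to 6: 5 is reduced without stereocontrol (NaBH4, CeCl3·7H2O, MeOH, −20 °C) to rac-heptadec-4-yn-3-ol F1. The racemate is resolved by acyl transfer with immobilized Candida antarctica lipase B and vinyl acetate in hexane at 30 °C. By the empirical size rule for lipase acylation of secondary alcohols (alkynyl arm large, ethyl medium) the R enantiomer should be converted into (R)-heptadec-4-yn-3-yl acetate F2, leaving 6 as the unreacted alcohol, separable on silica gel. The cost is at most half of the material.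

**Step 3.** The most likely failure is incomplete migration, leaving positional isomers of the internal alkyne, because the long-chain alkoxide is poorly soluble and the amide base is consumed by stray proton sources. Partial loss of configuration is possible if free propargylic alcohol persists before the alkoxide is fully formed. Fallback, from 9 back to 11, giving up the relocation and taking the stereocentre from the chiral pool:
- Sonogashira coupling of 9 with commercial undec-10-yn-1-ol F3 (conditions of step 4) gives 11-[3,5-bis(benzyloxy)phenyl]undec-10-yn-1-ol F4.
- CBr4/PPh3 in CH2Cl2 converts it into 1,3-bis(benzyloxy)-5-(11-bromoundec-1-yn-1-yl)benzene F5.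
- In parallel, commercial (S)-2-ethyloxirane F6 is opened at its CH2 terminus by LiC≡CH·H2NCH2CH2NH2 in DMSO to give (S)-hex-5-yn-3-ol F7; the C–O stereocentre is not touched.
- The dianion of F7 (n-BuLi, 2 equiv, THF/DMPU) is C-alkylated by F5 to give (S)-17-[3,5-bis(benzyloxy)phenyl]heptadeca-5,16-diyn-3-ol F8.
- Hydrogenation of F8 under the conditions of step 5 saturates both triple bonds, arriving at 11 and from there at 12.

**Step 4.** The most likely failure is oxidative (Glaser-type) dimerization of the alkyne outrunning a slow insertion of palladium into the C–Br bond, which would consume the chiral fragment. Fallback, from 8 back to 11, replacing the sp–sp2 coupling by an sp3–sp2 coupling: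
- Semihydrogenation of 8 (H2, Pd/CaCO3 poisoned with Pb(OAc)2, quinoline, EtOAc) gives (S)-heptadec-16-en-3-ol F9.
- 9-BBN (2.2 equiv, THF, 25 °C) adds to the terminal alkene in the anti-Markovnikov sense and borylates the hydroxyl, giving (S)-9-[15-(9-borabicyclo[3.3.1]nonan-9-yloxy)heptadecyl]-9-borabicyclo[3.3.1]nonane F10.
- F10 is coupled in the same flask with 9 (PdCl2(dppf), aqueous K3PO4, THF/DMF, 60 °C; B-alkyl Suzuki–Miyaura coupling) to give 11, the O-borinate being hydrolysed in the basic medium.
- 11 is then debenzylated under the conditions of step 5 to 12. No copper acetylide is present, so the dimerization pathway is closed.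

**Step 5.** The most likely failure is stalling of the hydrogenolysis at the mono-benzyl stage, through poisoning of the palladium surface by amine, phosphine or copper residues from step 4 or through low solubility of the waxy intermediates. Fallback, from 10 back to 12, separating the two tasks: the triple bond is saturated over Pd/C in EtOAc containing pyridine, which suppresses O-debenzylation, and 11 is isolated. The benzyl ethers are then removed by Lewis acid in place of hydrogen: BCl3 with pentamethylbenzene as cation scavenger, CH2Cl2, −78 °C, under which a secondary alcohol is only borylated transiently. This fallback makes no compound outside the list (entry F0).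

## Further compounds

F1 | step 2 | rac-heptadec-4-yn-3-ol | CCC(O)C#CCCCCCCCCCCCC
F2 | step 2 | (R)-heptadec-4-yn-3-yl acetate | CC[C@@H](OC(C)=O)C#CCCCCCCCCCCCC
F3 | step 3 | undec-10-yn-1-ol | OCCCCCCCCCC#C
F4 | step 3 | 11-[3,5-bis(benzyloxy)phenyl]undec-10-yn-1-ol | OCCCCCCCCCC#Cc1cc(OCc2ccccc2)cc(OCc2ccccc2)c1
F5 | step 3 | 1,3-bis(benzyloxy)-5-(11-bromoundec-1-yn-1-yl)benzene | BrCCCCCCCCCC#Cc1cc(OCc2ccccc2)cc(OCc2ccccc2)c1
F6 | step 3 | (S)-2-ethyloxirane | CC[C@H]1CO1
F7 | step 3 | (S)-hex-5-yn-3-ol | CC[C@H](O)CC#C
F8 | step 3 | (S)-17-[3,5-bis(benzyloxy)phenyl]heptadeca-5,16-diyn-3-ol | CC[C@H](O)CC#CCCCCCCCCCC#Cc1cc(OCc2ccccc2)cc(OCc2ccccc2)c1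
F9 | step 4 | (S)-heptadec-16-en-3-ol | CC[C@H](O)CCCCCCCCCCCCC=C
F10 | step 4 | (S)-9-[15-(9-borabicyclo[3.3.1]nonan-9-yloxy)heptadecyl]-9-borabicyclo[3.3.1]nonane | CC[C@H](OB1C2CCCC1CCC2)CCCCCCCCCCCCCCB1C2CCCC1CCC2
F0 | step 5 | none | none
A1 | alternative 1 | 3-[(S)-15-(tert-butyldimethylsilyloxy)heptadecyl]cyclobut-2-en-1-one | CC[C@H](O[Si](C)(C)C(C)(C)C)CCCCCCCCCCCCCCC1=CC(=O)C1
A2 | alternative 1 | ethoxyethyne | C#COCC
A3 | alternative 1 | (S)-3-ethoxy-5-[15-(tert-butyldimethylsilyloxy)heptadecyl]phenol | CC[C@H](O[Si](C)(C)C(C)(C)C)CCCCCCCCCCCCCCc1cc(O)cc(OCC)c1
A4 | alternative 2 | ethyllithium | [Li]CC
A5 | alternative 2 | 2-ethenyl-4,4,5,5-tetramethyl-1,3,2-dioxaborolane | C=CB1OC(C)(C)C(C)(C)O1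
A6 | alternative 2 | lithium ethenyl(ethyl)(pinacolato)borate | [Li+].CC[B-]1(C=C)OC(C)(C)C(C)(C)O1
A7 | alternative 2 | 1-[(E)-13-bromotridec-12-en-1-yl]-3,5-dimethoxybenzene | COc1cc(CCCCCCCCCCC/C=C/Br)cc(OC)c1
A8 | alternative 2 | (S,E)-2-[17-(3,5-dimethoxyphenyl)heptadec-5-en-3-yl]-4,4,5,5-tetramethyl-1,3,2-dioxaborolane | CC[C@H](B1OC(C)(C)C(C)(C)O1)C/C=C/CCCCCCCCCCCc1cc(OC)cc(OC)c1
A9 | alternative 3 | (S)-4-(tert-butyldimethylsilyloxy)hexanoic acid | CC[C@H](O[Si](C)(C)C(C)(C)C)CCC(=O)O
A10 | alternative 3 | 13-[3,5-bis(2,2-dimethylpropanoyloxy)phenyl]tridecanoic acid | OC(=O)CCCCCCCCCCCCc1cc(OC(=O)C(C)(C)C)cc(OC(=O)C(C)(C)C)c1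
A11 | alternative 3 | (S)-5-[15-(tert-butyldimethylsilyloxy)heptadecyl]-1,3-phenylene bis(2,2-dimethylpropanoate) | CC[C@H](O[Si](C)(C)C(C)(C)C)CCCCCCCCCCCCCCc1cc(OC(=O)C(C)(C)C)cc(OC(=O)C(C)(C)C)c1
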